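The target is cut at O1–C2 of the pyran (O1, C2 with ring B, C3, C4, C5, C6; C7 is the ring C carbinol on C5; C1'–C3' is the chain from C3 to ring A). C2 is a para-oxybenzylic ether whose ring B sits axial, cis to C1', the less stable setting. Joining C2' and C7 as the double bond of a sacrificial cyclohexene forces C1' and C7 axial, so ring B becomes equatorial when the C6 hydroxyl adds to the ring B quinone methide at C2. One operation closes the pyran and sets C2. The precursor is a cis-3,5-disubstituted 1-arylcyclohexene with free C6 hydroxyl, C2 acetate and silylated phenols.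

Key step: step 9

Locants O1, C2–C7 and C1'–C3' as defined above are used for all intermediates; TBS = tert-butyldimethylsilyl, TES = triethylsilyl, TBSO and TESO are the corresponding silyloxy groups.

Assumption: the proline-catalysed hydroxymethylation of step 1 follows the accepted enamine model (new centre S with L-proline, formaldehyde entering trans to the ester); should the two groups come out cis, D-proline would be used instead, since only the configuration at the ester-bearing carbon survives the equilibration of step 3.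

Step 1
Reactants: 1 ethyl 4-oxocyclohexane-1-carboxylate; 2 formaldehyde (37% aqueous solution)
Product: 3 ethyl (1S,3S)-3-(hydroxymethyl)-4-oxocyclohexane-1-carboxylate (hydroxymethyl trans to ester)
Conditions: L-proline (20 mol%), 37% aq. HCHO, DMSO, rt
Reagents that add atoms: none
Why: Proline enamine catalysis (direct organocatalytic aldol with formaldehyde, α-hydroxymethylation): the carboxylic acid of the L-proline enamine guides formaldehyde to the face that gives (S) at the new α-carbon, and of the two enantiotopic α-methylene groups the one should react whose enamine half-chair keeps the ester equatorial while the electrophile enters axially, which fixes the ester-bearing carbon (C3 of the target) as (1S) and leaves the hydroxymethyl trans for the moment.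

Step 2
Reactants: 3 ethyl (1S,3S)-3-(hydroxymethyl)-4-oxocyclohexane-1-carboxylate
Product: 4 ethyl (1S,3S)-4-oxo-3-[(triethylsilyloxy)methyl]cyclohexane-1-carboxylate (trans)
Conditions: TESCl, imidazole, CH2Cl2, 0 °C
Reagents that add atoms: chlorotriethylsilane, CC[Si](Cl)(CC)CC
Why: Imidazole-promoted silylation of the primary alcohol stops retro-aldol and dehydration of the β-hydroxy ketone and touches no stereocentre; the minor cis diastereomer of step 1 is removed by chromatography here, because after step 3 it would be the mirror image of 5.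

Step 3
Reactants: 4 ethyl (1S,3S)-4-oxo-3-[(triethylsilyloxy)methyl]cyclohexane-1-carboxylate
Product: 5 ethyl (1S,3R)-4-oxo-3-[(triethylsilyloxy)methyl]cyclohexane-1-carboxylate (cis)
Conditions: DBU (0.3 equiv), toluene, rt to 40 °C
Reagents that add atoms: none
Why: Base-catalysed enolisation and thermodynamic reprotonation (epimerisation) at the ketone α-carbon only, the ester α-proton being far less acidic, should favour the cis isomer that has both substituents equatorial, which sets C5 relative to C3; remaining 4 is separated and resubmitted, and silyloxide is too poor a leaving group for β-elimination under these mild conditions.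

Step 4
Reactants: 5 ethyl (1S,3R)-4-oxo-3-[(triethylsilyloxy)methyl]cyclohexane-1-carboxylate
Product: 7 ethyl (1S,5R)-5-[(triethylsilyloxy)methyl]-4-(trifluoromethylsulfonyloxy)cyclohex-3-ene-1-carboxylate, via lithium enolate 6 (not isolated)
Conditions: LiN(SiMe3)2, THF, −78 °C; then PhNTf2, −78 to 0 °C
Reagents that add atoms: N-phenylbis(trifluoromethanesulfonimide), O=S(=O)(N(c1ccccc1)S(=O)(=O)C(F)(F)F)C(F)(F)F
Why: Kinetic deprotonation by the hindered lithium amide at −78 °C takes a proton from the unsubstituted α-methylene instead of the substituted α-carbon or the ester, and O-sulfonylation of enolate 6 with PhNTf2 gives the less substituted enol triflate (enol triflate formation) without touching either stereocentre.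

Step 5
Reactants: 7 ethyl (1S,5R)-5-[(triethylsilyloxy)methyl]-4-(trifluoromethylsulfonyloxy)cyclohex-3-ene-1-carboxylate; 8 4-(tert-butyldimethylsilyloxy)phenylboronic acid
Product: 9 ethyl (1S,5S)-4-[4-(TBSO)phenyl]-5-[(TESO)methyl]cyclohex-3-ene-1-carboxylate
Conditions: Pd(PPh3)4 (5 mol%), K3PO4, KBr, dioxane, 85 °C
Reagents that add atoms: none
Why: Suzuki–Miyaura coupling of the alkenyl triflate with the arylboronic acid under zerovalent palladium catalysis places ring C on C7, and the anhydrous phosphate base spares the ester, both silyl ethers and the stereocentre next to the ester.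

Step 6
Reactants: 9 ethyl (1S,5S)-4-[4-(TBSO)phenyl]-5-[(TESO)methyl]cyclohex-3-ene-1-carboxylate
Product: 11 (1S,5S)-4-[4-(TBSO)phenyl]-5-[(TESO)methyl]cyclohex-3-ene-1-carbaldehyde, via aluminium hemiacetal 10 (not isolated)
Conditions: i-Bu2AlH (1.1 equiv), toluene, −78 °C; then MeOH, aq. potassium sodium tartrate
Reagents that add atoms: none
Why: Partial ester reduction with one equivalent of i-Bu2AlH at −78 °C stops at the tetrahedral aluminium hemiacetal 10, which releases the aldehyde only on cold work-up; 11 is used at once without chromatography so that its α-carbon (C3) cannot epimerise.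

Step 7
Reactants: 11 (1S,5S)-4-[4-(TBSO)phenyl]-5-[(TESO)methyl]cyclohex-3-ene-1-carbaldehyde; 12 (4-bromophenoxy)(tert-butyl)dimethylsilane
Product: 15 (RS)-[4-(TBSO)phenyl]{(1S,5S)-4-[4-(TBSO)phenyl]-5-[(TESO)methyl]cyclohex-3-en-1-yl}methyl acetate (both epimers at the acetoxy carbon C2), via aryl Grignard reagent 13 (not isolated), via bromomagnesium alkoxide 14 (not isolated)
Conditions: 12, Mg, THF, rt; add to 11, THF, −78 °C; then Ac2O, −78 °C to rt
Reagents that add atoms: acetic anhydride, CC(=O)OC(C)=O
Why: Grignard addition to the aldehyde and O-acetylation of the resulting magnesium alkoxide 14 in the same flask give the benzylic acetate directly; addition at −78 °C is faster than enolisation of the α-branched aldehyde, and the new carbinol centre (C2) is allowed to form as a mixture because step 9 erases it.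

Step 8
Reactants: 15 (RS)-[4-(TBSO)phenyl]{(1S,5S)-4-[4-(TBSO)phenyl]-5-[(TESO)methyl]cyclohex-3-en-1-yl}methyl acetate
Product: 16 (RS)-[4-(TBSO)phenyl]{(1S,5S)-5-(hydroxymethyl)-4-[4-(TBSO)phenyl]cyclohex-3-en-1-yl}methyl acetate (both C2 epimers)
Conditions: PPTS (0.2 equiv), MeOH/CH2Cl2, 0 °C to rt
Reagents that add atoms: none
Why: Acid-catalysed methanolysis (selective desilylation) removes the primary triethylsilyl ether while the aryl tert-butyldimethylsilyl ethers and the acetate resist PPTS, so that the C6 hydroxyl is free before the quinone methide is made; fluoride cleaves aryl silyl ethers faster than alkyl ones and would otherwise unmask the electrophile before its nucleophile.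

Step 9
Reactants: 16 (RS)-[4-(TBSO)phenyl]{(1S,5S)-5-(hydroxymethyl)-4-[4-(TBSO)phenyl]cyclohex-3-en-1-yl}methyl acetate
Product: 18 4,4'-[(1S,2R,5S)-3-oxabicyclo[3.3.1]non-6-ene-2,6-diyl]diphenol, via para-quinone methide 17 (not isolated)
Conditions: Bu4NF (2.5 equiv), THF (0.01 M), −40 °C to rt; aq. NH4Cl
Reagents that add atoms: none
Why: Fluoride removes both aryl silyl groups, the ring B phenoxide expels the benzylic acetate by 1,6-elimination to give para-quinone methide 17 (the same from either acetate epimer), and the C6 hydroxyl, already free, adds to the exocyclic carbon C2 in an oxa-1,6-conjugate addition that re-aromatises ring B and forms O1–C2. The closest known reaction type is the fluoride-triggered generation of a para-quinone methide from a silylated 4-hydroxybenzyl acetate with capture by a tethered alcohol. The pyran closes 6-exo-trig and becomes one ring of the 3-oxabicyclo[3.3.1]nonene. The new stereocentre C2 is set by the bicyclic frame: C1' and C7, tied together as the cyclohexene bridge, are axial on the forming pyran chair, so the chair-like transition state that keeps ring B equatorial (cis to C1', 2R) avoids the 1,3-diaxial contacts with the axial hydrogens on C4 and C6 that the epimer would suffer, and any reversal of the addition leads to the same, more stable epimer. The step needs ring closure to outrun tautomerisation of 17 to the C2=C3 styrene and capture by outside nucleophiles; this is secured by the free, cis-placed hydroxymethyl, which strain against the neighbouring aryl group already holds pseudoaxial over C3, and by low temperature and high dilution.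

Step 10
Reactants: 18 4,4'-[(1S,2R,5S)-3-oxabicyclo[3.3.1]non-6-ene-2,6-diyl]diphenol
Product: 19 (1S,2R,5S)-2,6-bis[4-(TBSO)phenyl]-3-oxabicyclo[3.3.1]non-6-ene
Conditions: TBSCl, imidazole, DMF, rt
Reagents that add atoms: tert-butyldimethylsilyl chloride, CC(C)(C)[Si](C)(C)Cl
Why: Imidazole-promoted silylation of the two phenols, the only hydroxyl groups present, restores the protection needed for the oxidative cleavage and the later organometallic steps.

Step 11
Reactants: 19 (1S,2R,5S)-2,6-bis[4-(TBSO)phenyl]-3-oxabicyclo[3.3.1]non-6-ene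
Product: 21 2-{(2R,3R,5R)-2-[4-(TBSO)phenyl]-5-[4-(TBSO)benzoyl]oxan-3-yl}acetaldehyde, via cis-diol 20 (not isolated)
Conditions: OsO4 (2 mol%), NaIO4, 2,6-lutidine, dioxane/H2O (3:1), rt
Reagents that add atoms: osmium tetroxide, O=[Os](=O)(=O)=O (transfers the oxygen atoms, regenerated by periodate); sodium periodate, [Na+].[O-]I(=O)(=O)=O (terminal oxidant)
Why: Lemieux–Johnson oxidation: OsO4 dihydroxylates the trisubstituted alkene from the face remote from the ring oxygen and periodate cleaves diol 20 in the same flask to the aryl ketone at C7 and the aldehyde at C2', which releases the pyran with C2, C3 and C5 unchanged; 2,6-lutidine keeps the medium near neutral and 21 is carried on at once, since C5 now lies next to a ketone.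

Step 12
Reactants: 21 2-{(2R,3R,5R)-2-[4-(TBSO)phenyl]-5-[4-(TBSO)benzoyl]oxan-3-yl}acetaldehyde
Product: 22 (2R,3R,5R)-2-[4-(TBSO)phenyl]-5-[4-(TBSO)benzoyl]-3-[(2E)-3-iodoprop-2-en-1-yl]oxane
Conditions: CrCl2, CHI3, THF/dioxane (1:6), 0 °C to rt
Reagents that add atoms: iodoform, IC(I)I
Why: Takai olefination: the geminal dichromium species formed from CHI3 and divalent chromium adds to the aldehyde far faster than to the hindered aryl ketone and gives the (E)-vinyl iodide, the usual geometry of this reaction and favoured further by dioxane, under non-basic conditions that leave C5 and C2 alone.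

Step 13
Reactants: 22 (2R,3R,5R)-2-[4-(TBSO)phenyl]-5-[4-(TBSO)benzoyl]-3-[(2E)-3-iodoprop-2-en-1-yl]oxane
Product: 23 (2R,3R,5R)-2-[4-(TBSO)phenyl]-5-{(R)-hydroxy[4-(TBSO)phenyl]methyl}-3-[(2E)-3-iodoprop-2-en-1-yl]oxane
Conditions: 2-methyl-CBS-oxazaborolidine (0.2 equiv, the antipode that gives the (7R) alcohol), catecholborane, toluene, −78 to −40 °C
Reagents that add atoms: none
Why: Corey–Bakshi–Shibata reduction: the oxazaborolidine of the appropriate handedness binds the ketone with the aryl ring as the larger group and delivers hydride to the face that gives the (R)-carbinol at C7, while catecholborane at low temperature leaves the vinyl iodide untouched.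

Step 14
Reactants: 23 (2R,3R,5R)-2-[4-(TBSO)phenyl]-5-{(R)-hydroxy[4-(TBSO)phenyl]methyl}-3-[(2E)-3-iodoprop-2-en-1-yl]oxane; 8 4-(tert-butyldimethylsilyloxy)phenylboronic acid
Product: 24 (2R,3S,5R)-2-[4-(TBSO)phenyl]-5-{(R)-hydroxy[4-(TBSO)phenyl]methyl}-3-{(2E)-3-[4-(TBSO)phenyl]prop-2-en-1-yl}oxane
Conditions: PdCl2(dppf) (5 mol%), aq. K3PO4, THF, rt
Reagents that add atoms: none
Why: Suzuki–Miyaura coupling of the alkenyl iodide with 8 attaches ring A to C3' with retention of the E geometry; the iodide couples at room temperature, which gives the aqueous base little chance to strip the ring B silyl ether and so expose C2 to epimerisation.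

Step 15
Reactants: 24 (2R,3S,5R)-2-[4-(TBSO)phenyl]-5-{(R)-hydroxy[4-(TBSO)phenyl]methyl}-3-{(2E)-3-[4-(TBSO)phenyl]prop-2-en-1-yl}oxane
Product: 25 4-[(1E)-3-{(2R,3S,5R)-5-[(R)-hydroxy(4-hydroxyphenyl)methyl]-2-(4-hydroxyphenyl)oxan-3-yl}prop-1-en-1-yl]phenol (CNP0182155.1)
Conditions: Bu4NF, AcOH (1:1), THF, 0 °C to rt
Reagents that add atoms: none
Why: Fluoride-mediated desilylation cleaves the three aryl silyl ethers, and the acetic acid buffer keeps the freed phenols protonated so that neither the C2 benzylic ether nor the C7 benzylic alcohol can ionise through a quinone methide; no stereocentre is touched.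

Compound list

1 | ethyl 4-oxocyclohexane-1-carboxylate | CCOC(=O)C1CCC(=O)CC1 | starting material
2 | formaldehyde (37% aqueous solution) | C=O | starting material
3 | ethyl (1S,3S)-3-(hydroxymethyl)-4-oxocyclohexane-1-carboxylate (trans) | C1CC(=O)[C@H](CO)C[C@H]1C(=O)OCC | intermediate
4 | ethyl (1S,3S)-4-oxo-3-[(triethylsilyloxy)methyl]cyclohexane-1-carboxylate (trans) | C1CC(=O)[C@H](CO[Si](CC)(CC)CC)C[C@H]1C(=O)OCC | intermediate
5 | ethyl (1S,3R)-4-oxo-3-[(triethylsilyloxy)methyl]cyclohexane-1-carboxylate (cis) | C1CC(=O)[C@@H](CO[Si](CC)(CC)CC)C[C@H]1C(=O)OCC | intermediate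
6 | lithium enolate of 5 on the side of the unsubstituted α-methylene | C1C=C(O[Li])[C@@H](CO[Si](CC)(CC)CC)C[C@H]1C(=O)OCC | intermediate
7 | ethyl (1S,5R)-5-[(triethylsilyloxy)methyl]-4-(trifluoromethylsulfonyloxy)cyclohex-3-ene-1-carboxylate | C1C=C(OS(=O)(=O)C(F)(F)F)[C@@H](CO[Si](CC)(CC)CC)C[C@H]1C(=O)OCC | intermediate
8 | 4-(tert-butyldimethylsilyloxy)phenylboronic acid | CC(C)(C)[Si](C)(C)Oc1ccc(B(O)O)cc1 | starting material
9 | ethyl (1S,5S)-4-[4-(TBSO)phenyl]-5-[(TESO)methyl]cyclohex-3-ene-1-carboxylate | C1C=C(c2ccc(O[Si](C)(C)C(C)(C)C)cc2)[C@@H](CO[Si](CC)(CC)CC)C[C@H]1C(=O)OCC | intermediate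
10 | diisobutylaluminium hemiacetal of 9 (ring stereocentres as in 9, acetal carbon unassigned) | C1C=C(c2ccc(O[Si](C)(C)C(C)(C)C)cc2)[C@@H](CO[Si](CC)(CC)CC)C[C@H]1C(OCC)O[Al](CC(C)C)CC(C)C | intermediate
11 | (1S,5S)-4-[4-(TBSO)phenyl]-5-[(TESO)methyl]cyclohex-3-ene-1-carbaldehyde | C1C=C(c2ccc(O[Si](C)(C)C(C)(C)C)cc2)[C@@H](CO[Si](CC)(CC)CC)C[C@H]1C=O | intermediate
12 | (4-bromophenoxy)(tert-butyl)dimethylsilane | CC(C)(C)[Si](C)(C)Oc1ccc(Br)cc1 | starting material
13 | [4-(tert-butyldimethylsilyloxy)phenyl]magnesium bromide | CC(C)(C)[Si](C)(C)Oc1ccc([Mg]Br)cc1 | intermediate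
14 | bromomagnesium alkoxide of the C2 carbinol formed from 11 and 13 (both C2 epimers) | C1C=C(c2ccc(O[Si](C)(C)C(C)(C)C)cc2)[C@@H](CO[Si](CC)(CC)CC)C[C@H]1C(O[Mg]Br)c1ccc(O[Si](C)(C)C(C)(C)C)cc1 | intermediate
15 | (RS)-[4-(TBSO)phenyl]{(1S,5S)-4-[4-(TBSO)phenyl]-5-[(TESO)methyl]cyclohex-3-en-1-yl}methyl acetate (both C2 epimers) | C1C=C(c2ccc(O[Si](C)(C)C(C)(C)C)cc2)[C@@H](CO[Si](CC)(CC)CC)C[C@H]1C(OC(C)=O)c1ccc(O[Si](C)(C)C(C)(C)C)cc1 | intermediate
16 | (RS)-[4-(TBSO)phenyl]{(1S,5S)-5-(hydroxymethyl)-4-[4-(TBSO)phenyl]cyclohex-3-en-1-yl}methyl acetate (both C2 epimers) | C1C=C(c2ccc(O[Si](C)(C)C(C)(C)C)cc2)[C@@H](CO)C[C@H]1C(OC(C)=O)c1ccc(O[Si](C)(C)C(C)(C)C)cc1 | intermediate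
17 | 4-{[(1S,5S)-5-(hydroxymethyl)-4-(4-hydroxyphenyl)cyclohex-3-en-1-yl]methylidene}cyclohexa-2,5-dien-1-one | C1C=C(c2ccc(O)cc2)[C@@H](CO)C[C@H]1C=C1C=CC(=O)C=C1 | intermediate
18 | 4,4'-[(1S,2R,5S)-3-oxabicyclo[3.3.1]non-6-ene-2,6-diyl]diphenol | C1C=C(c3ccc(O)cc3)[C@@H]2C[C@H]1[C@H](c1ccc(O)cc1)OC2 | intermediate
19 | (1S,2R,5S)-2,6-bis[4-(TBSO)phenyl]-3-oxabicyclo[3.3.1]non-6-ene | C1C=C(c3ccc(O[Si](C)(C)C(C)(C)C)cc3)[C@@H]2C[C@H]1[C@H](c1ccc(O[Si](C)(C)C(C)(C)C)cc1)OC2 | intermediate
20 | 6,7-cis-diol of 19, both hydroxyls on the face remote from the ring oxygen | C1[C@H](O)[C@@](O)(c3ccc(O[Si](C)(C)C(C)(C)C)cc3)[C@@H]2C[C@H]1[C@H](c1ccc(O[Si](C)(C)C(C)(C)C)cc1)OC2 | intermediate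
21 | 2-{(2R,3R,5R)-2-[4-(TBSO)phenyl]-5-[4-(TBSO)benzoyl]oxan-3-yl}acetaldehyde | O=CC[C@H]2C[C@@H](C(=O)c3ccc(O[Si](C)(C)C(C)(C)C)cc3)CO[C@H]2c2ccc(O[Si](C)(C)C(C)(C)C)cc2 | intermediate
22 | (2R,3R,5R)-2-[4-(TBSO)phenyl]-5-[4-(TBSO)benzoyl]-3-[(2E)-3-iodoprop-2-en-1-yl]oxane | I/C=C/C[C@H]2C[C@@H](C(=O)c3ccc(O[Si](C)(C)C(C)(C)C)cc3)CO[C@H]2c2ccc(O[Si](C)(C)C(C)(C)C)cc2 | intermediate
23 | (2R,3R,5R)-2-[4-(TBSO)phenyl]-5-{(R)-hydroxy[4-(TBSO)phenyl]methyl}-3-[(2E)-3-iodoprop-2-en-1-yl]oxane | I/C=C/C[C@H]2C[C@@H]([C@@H](O)c3ccc(O[Si](C)(C)C(C)(C)C)cc3)CO[C@H]2c2ccc(O[Si](C)(C)C(C)(C)C)cc2 | intermediate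
24 | (2R,3S,5R)-2-[4-(TBSO)phenyl]-5-{(R)-hydroxy[4-(TBSO)phenyl]methyl}-3-{(2E)-3-[4-(TBSO)phenyl]prop-2-en-1-yl}oxane | CC(C)(C)[Si](C)(C)Oc1ccc(/C=C/C[C@H]2C[C@@H]([C@@H](O)c3ccc(O[Si](C)(C)C(C)(C)C)cc3)CO[C@H]2c2ccc(O[Si](C)(C)C(C)(C)C)cc2)cc1 | intermediate
25 | 4-[(1E)-3-{(2R,3S,5R)-5-[(R)-hydroxy(4-hydroxyphenyl)methyl]-2-(4-hydroxyphenyl)oxan-3-yl}prop-1-en-1-yl]phenol | Oc1ccc(/C=C/C[C@H]2C[C@@H]([C@@H](O)c3ccc(O)cc3)CO[C@H]2c2ccc(O)cc2)cc1 | target

Total step count: 15. Longest linear sequence: 15 steps (1 to 25).

Steps most likely to fail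

Step 9. The quinone methide may tautomerise to the conjugated C2=C3 styrene, or be captured by water carried in with the fluoride or by another phenoxide, before the 6-exo closure, which has to pass through a diaxial conformer. The fallback sets out from 16 and keeps the phenol silyl groups on. BF3·OEt2 in CH2Cl2 at −40 °C ionises the benzylic acetate to the 4-silyloxybenzyl cation, and the C6 hydroxyl closes the ether by an SN1 etherification under thermodynamic control. Proton loss to the styrene is reversible in acid, and the same conformational argument places ring B equatorial. This should give 19 directly, so the fallback rejoins the route at 19 and step 10 is skipped; it makes no compound outside the list (F0).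

Step 1. The two enantiotopic α-methylene groups may be poorly distinguished, because the ester has only a small equatorial preference, and the β-hydroxy ketone may be lost by dehydration or a second hydroxymethylation. The fallback sets out from 1. Enantiotopic deprotonation with lithium (R,R)-bis(1-phenylethyl)amide and Me3SiCl as internal quench (THF, −78 °C) should give ethyl (1S)-4-[(trimethylsilyl)oxy]cyclohex-3-ene-1-carboxylate F1; the amide enantiomer is the one that leads to the (1S) enol ether, expected to be (R,R) by analogy with 4-alkylcyclohexanones. A Yb(OTf)3-catalysed Mukaiyama aldol with aqueous formaldehyde should then give 3 mixed with its C3 epimer ethyl (1S,3R)-3-(hydroxymethyl)-4-oxocyclohexane-1-carboxylate F2. Silylation as in step 2 turns these into 4 and 5, and the equilibration of step 3 converges on 5, where the route is rejoined. Here the ester-bearing carbon is set by the choice of proton and not by the enamine face, so the cis or trans outcome of the aldol no longer matters.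

Step 13. Facial selectivity may be poor, because the branched ring carbon C5 rivals the aryl group in size at the oxazaborolidine, or because the ring stereocentres oppose the catalyst. The fallback sets out from 22. Asymmetric transfer hydrogenation with RuCl(p-cymene)[(R,R)-TsDPEN] in HCO2H/Et3N recognises the aryl ring through a CH–π contact instead of through bulk, and should give the same (7R) alcohol 23, where the route is rejoined; it makes no compound outside the list (F0).

Further compounds
F1 | step 1 | ethyl (1S)-4-[(trimethylsilyl)oxy]cyclohex-3-ene-1-carboxylate | C1CC(O[Si](C)(C)C)=CC[C@H]1C(=O)OCC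
F2 | step 1 | ethyl (1S,3R)-3-(hydroxymethyl)-4-oxocyclohexane-1-carboxylate | C1CC(=O)[C@@H](CO)C[C@H]1C(=O)OCC
F0 | step 9 | none | none
F0 | step 13 | none | none
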